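## Retrosynthetic overview

1. Target ⇐ removal of seven MOM groups ⇐ Claisen–Schmidt condensation that installs the chalcone arm on a protected acetyl cyclohexenyl aryl ketone.
2. Aryl ketone ⇐ Negishi acylation of a cyclohexene carboxylic acid chloride with the arylzinc of 2-prenylresorcinol bis-MOM ether.
3. Cyclohexene (the only ring that is built) ⇐ ring-closing metathesis of a 1,6-diene acid, whose C-1 and C-2 centres come from an Ireland–Claisen rearrangement (1,3-chirality transfer from an R allylic alcohol).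
4. Acid half ⇐ key C–C bond: carbene-derived homoenolate of a cinnamaldehyde (β-carbon as nucleophile) plus a π-methallylpalladium electrophile, which sets the C-6 centre.
5. Ring order: the four benzene rings are bought; the cyclohexene is closed once, by metathesis, after all three stereocentres are in place.

Assumption: the (5aS,10bR) enantiomer of the aminoindanol triazolium salt is taken to give the 3S ester 8; should it give 3R, its mirror image is used.

Cyclohexene numbering used below: C-1 carries the aroyl group, C-2 the acetyl/chalcone aryl ring, C-6 the 2,4-dioxygenated phenyl ring (C-1/C-2/C-6 = C-4''/C-3''/C-5'' of the natural product; target 1R,2S,6S).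

## Route

Step 1
Reactants: 1 2,4-dihydroxybenzaldehyde
Product: 2 2,4-bis(methoxymethoxy)benzaldehyde
Conditions: NaH, MOMCl, DMF, 0 °C to rt
Reagents that add atoms: chloromethyl methyl ether (MOMCl), COCCl
Why: Williamson O-alkylation of both phenoxides gives the bis-MOM ether, which withstands all later basic and organometallic steps; no stereocentre is formed.

Step 2
Reactants: 2 2,4-bis(methoxymethoxy)benzaldehyde; 3 (triphenylphosphoranylidene)acetaldehyde
Product: 4 (2E)-3-[2,4-bis(methoxymethoxy)phenyl]prop-2-enal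
Conditions: toluene, 80 °C
Reagents that add atoms: none
Why: Wittig two-carbon homologation with a stabilised ylide gives the E enal selectively.

Step 3
Reactants: 5 2-methylprop-2-en-1-ol; 6 2,2,2-trifluoroethyl carbonochloridate
Product: 7 2-methylprop-2-en-1-yl 2,2,2-trifluoroethyl carbonate
Conditions: pyridine, CH2Cl2, 0 °C
Reagents that add atoms: none
Why: Acylation of the alcohol by the chloroformate gives a mixed carbonate that later releases both the allyl electrophile and an aprotic alkoxide.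

Step 4
Reactants: 4 (2E)-3-[2,4-bis(methoxymethoxy)phenyl]prop-2-enal; 7 2-methylprop-2-en-1-yl 2,2,2-trifluoroethyl carbonate
Product: 8 2,2,2-trifluoroethyl (3S)-3-[2,4-bis(methoxymethoxy)phenyl]-5-methylhex-5-enoate
Conditions: (5aS,10bR)-2-(2,4,6-trimethylphenyl)-5a,10b-dihydro-4H,6H-indeno[2,1-b][1,2,4]triazolo[4,3-d][1,4]oxazin-2-ium tetrafluoroborate (10 mol%), Pd2(dba)3 (2.5 mol%), Xantphos (6 mol%), THF, 23 °C
Reagents that add atoms: none
Why: Proposed new method: the carbene converts enal 4 into its homoenolate, whose β-carbon (electrophilic in the free enal) attacks the (η3-2-methylallyl)palladium cation formed when zerovalent palladium ionises carbonate 7 with loss of CO2, the released trifluoroethoxide is the only base and then captures the acyl azolium to close both cycles without a protic source that would protonate the β-carbon, and the chiral triazolylidene shields one face of the β-carbon so the 3S centre is set under catalyst control; the closest known reactions are the cooperative carbene/palladium homoenolate allylations in enantioselective (4+3) annulations of enals with vinyl benzoxazinanones and carbene redox esterifications of enals.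

Step 5
Reactants: 9 1-(2,4-dihydroxyphenyl)ethan-1-one
Product: 10 1-(2,4-dihydroxy-3-iodophenyl)ethan-1-one
Conditions: I2, HIO3, EtOH/H2O, 35 °C
Reagents that add atoms: iodine, II; iodic acid, OI(=O)=O
Why: Electrophilic aromatic iodination at the doubly activated position between the two hydroxyl groups gives the 3-iodide.

Step 6
Reactants: 10 1-(2,4-dihydroxy-3-iodophenyl)ethan-1-one
Product: 11 1-[3-iodo-2,4-bis(methoxymethoxy)phenyl]ethan-1-one
Conditions: NaH, MOMCl, DMF, 0 °C to rt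
Reagents that add atoms: chloromethyl methyl ether (MOMCl), COCCl
Why: Williamson O-alkylation protects both phenols, including the hydrogen-bonded one, as MOM ethers.

Step 7
Reactants: 11 1-[3-iodo-2,4-bis(methoxymethoxy)phenyl]ethan-1-one; 12 (2R)-but-3-en-2-ol
Product: 13 1-[3-[(1E,3R)-3-hydroxybut-1-en-1-yl]-2,4-bis(methoxymethoxy)phenyl]ethan-1-one
Conditions: Pd(OAc)2 (5 mol%), Ag2CO3, DMF, 60 °C
Reagents that add atoms: none
Why: Mizoroki–Heck arylation at the terminal alkene carbon under silver-mediated halide abstraction directs β-hydride elimination to the benzylic side, giving the E allylic alcohol and leaving the R carbinol centre of 12 untouched.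

Step 8
Reactants: 8 2,2,2-trifluoroethyl (3S)-3-[2,4-bis(methoxymethoxy)phenyl]-5-methylhex-5-enoate; 13 1-[3-[(1E,3R)-3-hydroxybut-1-en-1-yl]-2,4-bis(methoxymethoxy)phenyl]ethan-1-one
Product: 17 (2R,3S,4E)-3-[3-acetyl-2,6-bis(methoxymethoxy)phenyl]-2-[(1S)-1-[2,4-bis(methoxymethoxy)phenyl]-3-methylbut-3-en-1-yl]hex-4-enoic acid, via allyl ester 14 (not isolated), via silyl ketene acetal 15 (not isolated), via silyl ester 16 (not isolated)
Conditions: 13, LiN(iPr)2 (1.0 equiv), THF, −78 °C, then 8, −78 to 0 °C; then DMPU, LiN(iPr)2 (2.5 equiv), Me3SiCl, −78 to 23 °C; then aq. citric acid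
Reagents that add atoms: none
Why: Ester exchange of the activated trifluoroethyl ester with the lithium alkoxide of 13 is followed by an Ireland–Claisen rearrangement in which the Z silyl ketene acetal (THF/DMPU) reacts through a chair transition state with the carbinol methyl equatorial, so the R carbinol centre is relayed to the 3S centre with an E alkene and the ketene acetal geometry sets 2R, while the aryl methyl ketone travels as its silyl enol ether and returns on work-up.

Step 9
Reactants: 17 (2R,3S,4E)-3-[3-acetyl-2,6-bis(methoxymethoxy)phenyl]-2-[(1S)-1-[2,4-bis(methoxymethoxy)phenyl]-3-methylbut-3-en-1-yl]hex-4-enoic acid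
Product: 18 (1R,2S,6S)-2-[3-acetyl-2,6-bis(methoxymethoxy)phenyl]-6-[2,4-bis(methoxymethoxy)phenyl]-4-methylcyclohex-3-ene-1-carboxylic acid
Conditions: second-generation Grubbs catalyst [RuCl2(=CHPh)(PCy3)(H2IMes)] (5 mol%), CH2Cl2, 40 °C
Reagents that add atoms: none
Why: Ring-closing metathesis between the propenyl and methallyl groups closes the trisubstituted cyclohexene with loss of propene and touches none of the three stereocentres.

Step 10
Reactants: 19 benzene-1,3-diol
Product: 20 1,3-bis(methoxymethoxy)benzene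
Conditions: NaH, MOMCl, DMF, 0 °C to rt
Reagents that add atoms: chloromethyl methyl ether (MOMCl), COCCl
Why: Williamson O-alkylation gives the bis-MOM ether, which also serves as the directing group for the two metalations that follow.

Step 11
Reactants: 20 1,3-bis(methoxymethoxy)benzene; 21 1-bromo-3-methylbut-2-ene
Product: 23 1,3-bis(methoxymethoxy)-2-(3-methylbut-2-en-1-yl)benzene, via aryllithium 22 (not isolated)
Conditions: n-BuLi, THF, 0 °C; then CuI (10 mol%), 21, −78 °C to rt
Reagents that add atoms: none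
Why: Directed ortho-metalation between the two MOM ethers followed by copper-catalysed SN2 alkylation places the prenyl group at C-2 regiospecifically.

Step 12
Reactants: 18 (1R,2S,6S)-2-[3-acetyl-2,6-bis(methoxymethoxy)phenyl]-6-[2,4-bis(methoxymethoxy)phenyl]-4-methylcyclohex-3-ene-1-carboxylic acid; 23 1,3-bis(methoxymethoxy)-2-(3-methylbut-2-en-1-yl)benzene
Product: 27 [(1R,2S,6S)-2-[3-acetyl-2,6-bis(methoxymethoxy)phenyl]-6-[2,4-bis(methoxymethoxy)phenyl]-4-methylcyclohex-3-en-1-yl][2,4-bis(methoxymethoxy)-3-(3-methylbut-2-en-1-yl)phenyl]methanone, via acid chloride 24 (not isolated), via aryllithium 25 (not isolated), via arylzinc chloride 26 (not isolated)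
Conditions: 18, 1-chloro-N,N,2-trimethylprop-1-en-1-amine, CH2Cl2, 0 °C to rt; 23, n-BuLi, TMEDA, THF, 0 °C, then ZnCl2; then Pd(PPh3)4 (5 mol%), THF, rt
Reagents that add atoms: none
Why: Negishi acylation joins the acid chloride (formed under neutral conditions) with the arylzinc obtained by MOM-directed ortho-lithiation and transmetalation, a nucleophile that spares the acetyl group; the ring stereocentres are retained and any C-1 epimer converges in step 14.

Step 13
Reactants: 28 4-hydroxybenzaldehyde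
Product: 29 4-(methoxymethoxy)benzaldehyde
Conditions: NaH, MOMCl, DMF, 0 °C
Reagents that add atoms: chloromethyl methyl ether (MOMCl), COCCl
Why: Williamson O-alkylation masks the phenol so the aldehyde stays electrophilic under the hydroxide conditions of step 14.

Step 14
Reactants: 27 [(1R,2S,6S)-2-[3-acetyl-2,6-bis(methoxymethoxy)phenyl]-6-[2,4-bis(methoxymethoxy)phenyl]-4-methylcyclohex-3-en-1-yl][2,4-bis(methoxymethoxy)-3-(3-methylbut-2-en-1-yl)phenyl]methanone; 29 4-(methoxymethoxy)benzaldehyde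
Product: 30 [(1R,2S,6S)-2-[2,6-bis(methoxymethoxy)-3-[(2E)-3-[4-(methoxymethoxy)phenyl]prop-2-enoyl]phenyl]-6-[2,4-bis(methoxymethoxy)phenyl]-4-methylcyclohex-3-en-1-yl][2,4-bis(methoxymethoxy)-3-(3-methylbut-2-en-1-yl)phenyl]methanone
Conditions: KOH, EtOH/H2O, rt to 40 °C
Reagents that add atoms: none
Why: Claisen–Schmidt aldol condensation at the only methyl ketone gives the E chalcone, and the hydroxide equilibrates C-1 (the one enolisable centre) to the 1,2-cis-1,6-trans isomer, expected to be the more stable because the aroyl and C-6 aryl groups are both equatorial with the C-2 aryl pseudoaxial.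

Step 15
Reactants: 30 [(1R,2S,6S)-2-[2,6-bis(methoxymethoxy)-3-[(2E)-3-[4-(methoxymethoxy)phenyl]prop-2-enoyl]phenyl]-6-[2,4-bis(methoxymethoxy)phenyl]-4-methylcyclohex-3-en-1-yl][2,4-bis(methoxymethoxy)-3-(3-methylbut-2-en-1-yl)phenyl]methanone
Product: 31 [(1R,2S,6S)-2-[2,6-dihydroxy-3-[(2E)-3-(4-hydroxyphenyl)prop-2-enoyl]phenyl]-6-(2,4-dihydroxyphenyl)-4-methylcyclohex-3-en-1-yl][2,4-dihydroxy-3-(3-methylbut-2-en-1-yl)phenyl]methanone
Conditions: 3 M aq. HCl, MeOH, 40 °C
Reagents that add atoms: none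
Why: Acid-catalysed acetal methanolysis removes all seven MOM groups under conditions mild enough to leave the prenyl group, the chalcone and the three stereocentres unchanged.

## Compound list

1 | 2,4-dihydroxybenzaldehyde | O=Cc1ccc(O)cc1O | starting material
2 | 2,4-bis(methoxymethoxy)benzaldehyde | COCOc1ccc(C=O)c(OCOC)c1 | intermediate
3 | (triphenylphosphoranylidene)acetaldehyde | O=CC=P(c1ccccc1)(c1ccccc1)c1ccccc1 | starting material
4 | (2E)-3-[2,4-bis(methoxymethoxy)phenyl]prop-2-enal | O=C/C=C/c1ccc(OCOC)cc1OCOC | intermediate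
5 | 2-methylprop-2-en-1-ol | C=C(C)CO | starting material
6 | 2,2,2-trifluoroethyl carbonochloridate | O=C(Cl)OCC(F)(F)F | starting material
7 | 2-methylprop-2-en-1-yl 2,2,2-trifluoroethyl carbonate | C=C(C)COC(=O)OCC(F)(F)F | intermediate
8 | 2,2,2-trifluoroethyl (3S)-3-[2,4-bis(methoxymethoxy)phenyl]-5-methylhex-5-enoate | O=C(OCC(F)(F)F)C[C@@H](c1ccc(OCOC)cc1OCOC)CC(C)=C | intermediate
9 | 1-(2,4-dihydroxyphenyl)ethan-1-one | CC(=O)c1ccc(O)cc1O | starting material
10 | 1-(2,4-dihydroxy-3-iodophenyl)ethan-1-one | CC(=O)c1ccc(O)c(I)c1O | intermediate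
11 | 1-[3-iodo-2,4-bis(methoxymethoxy)phenyl]ethan-1-one | CC(=O)c1ccc(OCOC)c(I)c1OCOC | intermediate
12 | (2R)-but-3-en-2-ol | C[C@@H](O)C=C | starting material
13 | 1-[3-[(1E,3R)-3-hydroxybut-1-en-1-yl]-2,4-bis(methoxymethoxy)phenyl]ethan-1-one | C[C@@H](O)/C=C/c1c(OCOC)ccc(C(C)=O)c1OCOC | intermediate
14 | (2R,3E)-4-[3-acetyl-2,6-bis(methoxymethoxy)phenyl]but-3-en-2-yl (3S)-3-[2,4-bis(methoxymethoxy)phenyl]-5-methylhex-5-enoate | C[C@@H](OC(=O)C[C@@H](c1ccc(OCOC)cc1OCOC)CC(C)=C)/C=C/c1c(OCOC)ccc(C(C)=O)c1OCOC | intermediate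
15 | bis(trimethylsilyl) derivative of 14: Z O-silyl ketene acetal of the ester (aryl-bearing carbon cis to OSiMe3) and trimethylsilyl enol ether of the acetyl group; carbinol R, benzylic centre S | C[C@@H](O/C(O[Si](C)(C)C)=C/[C@@H](c1ccc(OCOC)cc1OCOC)CC(C)=C)/C=C/c1c(OCOC)ccc(C(=C)O[Si](C)(C)C)c1OCOC | intermediate
16 | trimethylsilyl (2R,3S,4E)-2-[(1S)-1-[2,4-bis(methoxymethoxy)phenyl]-3-methylbut-3-en-1-yl]-3-[2,6-bis(methoxymethoxy)-3-[1-(trimethylsilyloxy)ethenyl]phenyl]hex-4-enoate | C[Si](C)(C)OC(=O)[C@H]([C@@H](c1ccc(OCOC)cc1OCOC)CC(C)=C)[C@@H](c1c(OCOC)ccc(C(=C)O[Si](C)(C)C)c1OCOC)/C=C/C | intermediate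
17 | (2R,3S,4E)-3-[3-acetyl-2,6-bis(methoxymethoxy)phenyl]-2-[(1S)-1-[2,4-bis(methoxymethoxy)phenyl]-3-methylbut-3-en-1-yl]hex-4-enoic acid | OC(=O)[C@H]([C@@H](c1ccc(OCOC)cc1OCOC)CC(C)=C)[C@@H](c1c(OCOC)ccc(C(C)=O)c1OCOC)/C=C/C | intermediate
18 | (1R,2S,6S)-2-[3-acetyl-2,6-bis(methoxymethoxy)phenyl]-6-[2,4-bis(methoxymethoxy)phenyl]-4-methylcyclohex-3-ene-1-carboxylic acid | OC(=O)[C@H]1[C@@H](c2c(OCOC)ccc(C(C)=O)c2OCOC)C=C(C)C[C@@H]1c1ccc(OCOC)cc1OCOC | intermediate
19 | benzene-1,3-diol (resorcinol) | Oc1cccc(O)c1 | starting material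
20 | 1,3-bis(methoxymethoxy)benzene | COCOc1cccc(OCOC)c1 | intermediate
21 | 1-bromo-3-methylbut-2-ene | CC(C)=CCBr | starting material
22 | [2,6-bis(methoxymethoxy)phenyl]lithium | [Li]c1c(OCOC)cccc1OCOC | intermediate
23 | 1,3-bis(methoxymethoxy)-2-(3-methylbut-2-en-1-yl)benzene | CC(C)=CCc1c(OCOC)cccc1OCOC | intermediate
24 | (1R,2S,6S)-2-[3-acetyl-2,6-bis(methoxymethoxy)phenyl]-6-[2,4-bis(methoxymethoxy)phenyl]-4-methylcyclohex-3-ene-1-carbonyl chloride | O=C(Cl)[C@H]1[C@@H](c2c(OCOC)ccc(C(C)=O)c2OCOC)C=C(C)C[C@@H]1c1ccc(OCOC)cc1OCOC | intermediate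
25 | [2,4-bis(methoxymethoxy)-3-(3-methylbut-2-en-1-yl)phenyl]lithium | CC(C)=CCc1c(OCOC)ccc([Li])c1OCOC | intermediate
26 | [2,4-bis(methoxymethoxy)-3-(3-methylbut-2-en-1-yl)phenyl]zinc chloride | CC(C)=CCc1c(OCOC)ccc([Zn]Cl)c1OCOC | intermediate
27 | [(1R,2S,6S)-2-[3-acetyl-2,6-bis(methoxymethoxy)phenyl]-6-[2,4-bis(methoxymethoxy)phenyl]-4-methylcyclohex-3-en-1-yl][2,4-bis(methoxymethoxy)-3-(3-methylbut-2-en-1-yl)phenyl]methanone | CC(C)=CCc1c(OCOC)ccc(C(=O)[C@H]2[C@@H](c3c(OCOC)ccc(C(C)=O)c3OCOC)C=C(C)C[C@@H]2c2ccc(OCOC)cc2OCOC)c1OCOC | intermediate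
28 | 4-hydroxybenzaldehyde | O=Cc1ccc(O)cc1 | starting material
29 | 4-(methoxymethoxy)benzaldehyde | COCOc1ccc(C=O)cc1 | intermediate
30 | [(1R,2S,6S)-2-[2,6-bis(methoxymethoxy)-3-[(2E)-3-[4-(methoxymethoxy)phenyl]prop-2-enoyl]phenyl]-6-[2,4-bis(methoxymethoxy)phenyl]-4-methylcyclohex-3-en-1-yl][2,4-bis(methoxymethoxy)-3-(3-methylbut-2-en-1-yl)phenyl]methanone | CC(C)=CCc1c(OCOC)ccc(C(=O)[C@H]2[C@@H](c3c(OCOC)ccc(C(=O)/C=C/c4ccc(OCOC)cc4)c3OCOC)C=C(C)C[C@@H]2c2ccc(OCOC)cc2OCOC)c1OCOC | intermediate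
31 | [(1R,2S,6S)-2-[2,6-dihydroxy-3-[(2E)-3-(4-hydroxyphenyl)prop-2-enoyl]phenyl]-6-(2,4-dihydroxyphenyl)-4-methylcyclohex-3-en-1-yl][2,4-dihydroxy-3-(3-methylbut-2-en-1-yl)phenyl]methanone (CNP0283121.1) | CC(C)=CCc1c(O)ccc(C(=O)[C@H]2[C@@H](c3c(O)ccc(C(=O)/C=C/c4ccc(O)cc4)c3O)C=C(C)C[C@@H]2c2ccc(O)cc2O)c1O | target

## Step count and risks

Total step count: 15.

Longest linear sequence: 8 steps (steps 1, 2, 4, 8, 9, 12, 14, 15 from compound 1; the branch from compound 9 through steps 5, 6, 7, 8, 9, 12, 14, 15 is equally long).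

The three steps most likely to fail:

Step 4 (the carbene and the palladium catalyst may deactivate each other, or the β-carbon may be protonated instead of allylated). The fallback sets out from 4 and comes back at 8. The same triazolium catalyst, without palladium, adds the homoenolate of 4 to 2-nitropropene (a well-precedented acceptor class) with 2,2,2-trifluoroethanol as acyl acceptor, giving 2,2,2-trifluoroethyl (3S)-3-[2,4-bis(methoxymethoxy)phenyl]-5-nitrohexanoate F1. An oxidative Nef reaction (DBU, then KHSO5) converts it into the keto ester 2,2,2-trifluoroethyl (3S)-3-[2,4-bis(methoxymethoxy)phenyl]-5-oxohexanoate F2. Methylenation of the ketone with Cp2Ti(CH3)2 in toluene at 65 °C then gives 8.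

Step 7 (a doubly ortho-substituted aryl iodide is a slow Heck partner, and β-hydride elimination toward the carbinol would give a saturated ketone). The fallback sets out from 11 and comes back at 13. Hydroboration of (2R)-but-3-yn-2-ol with pinacolborane (Cp2Zr(H)Cl catalyst) gives the alkenylboronate (2R,3E)-4-(4,4,5,5-tetramethyl-1,3,2-dioxaborolan-2-yl)but-3-en-2-ol F3. Suzuki–Miyaura coupling of F3 with 11 (Pd(OAc)2, SPhos, K3PO4, THF/H2O, 60 °C) forms the same C–C bond with fixed E geometry and no β-hydride issue, giving 13.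

Step 8 (the free acetyl group competes for base, and a telescoped exchange/rearrangement is demanding). The fallback sets out from 8, uses 13 and 25, and comes back at 27, bypassing steps 9 and 12. Ester 8 is exchanged (NaOCH3, CH3OH) to methyl (3S)-3-[2,4-bis(methoxymethoxy)phenyl]-5-methylhex-5-enoate F4. Aryllithium 25 is quenched with methyl chloroformate to give methyl 2,4-bis(methoxymethoxy)-3-(3-methylbut-2-en-1-yl)benzoate F5. Crossed Claisen condensation of the lithium enolate of F4 with F5 gives the β-keto ester methyl (3S)-2-[2,4-bis(methoxymethoxy)-3-(3-methylbut-2-en-1-yl)benzoyl]-3-[2,4-bis(methoxymethoxy)phenyl]-5-methylhex-5-enoate F6. Heating F6 with 13 (DMAP, xylene, 110 to 140 °C), conditions under which the acetyl group is not enolised, exchanges the ester to the allyl β-keto ester (2R,3E)-4-[3-acetyl-2,6-bis(methoxymethoxy)phenyl]but-3-en-2-yl (3S)-2-[2,4-bis(methoxymethoxy)-3-(3-methylbut-2-en-1-yl)benzoyl]-3-[2,4-bis(methoxymethoxy)phenyl]-5-methylhex-5-enoate F7. F7 undergoes Carroll rearrangement and decarboxylation in the same pot, with the same 1,3-chirality transfer, to the dienyl ketone (3S,4E)-3-[3-acetyl-2,6-bis(methoxymethoxy)phenyl]-1-[2,4-bis(methoxymethoxy)-3-(3-methylbut-2-en-1-yl)phenyl]-2-[(1S)-1-[2,4-bis(methoxymethoxy)phenyl]-3-methylbut-3-en-1-yl]hex-4-en-1-one F8. Ring-closing metathesis under the step 9 conditions, followed by DBU to equilibrate C-1, gives 27.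

Further compounds

F1 | step 4 | 2,2,2-trifluoroethyl (3S)-3-[2,4-bis(methoxymethoxy)phenyl]-5-nitrohexanoate (both C-5 epimers) | O=C(OCC(F)(F)F)C[C@@H](c1ccc(OCOC)cc1OCOC)CC(C)[N+](=O)[O-]
F2 | step 4 | 2,2,2-trifluoroethyl (3S)-3-[2,4-bis(methoxymethoxy)phenyl]-5-oxohexanoate | O=C(OCC(F)(F)F)C[C@@H](c1ccc(OCOC)cc1OCOC)CC(C)=O
F3 | step 7 | (2R,3E)-4-(4,4,5,5-tetramethyl-1,3,2-dioxaborolan-2-yl)but-3-en-2-ol | C[C@@H](O)/C=C/B1OC(C)(C)C(C)(C)O1
F4 | step 8 | methyl (3S)-3-[2,4-bis(methoxymethoxy)phenyl]-5-methylhex-5-enoate | COC(=O)C[C@@H](c1ccc(OCOC)cc1OCOC)CC(C)=C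
F5 | step 8 | methyl 2,4-bis(methoxymethoxy)-3-(3-methylbut-2-en-1-yl)benzoate | COC(=O)c1ccc(OCOC)c(CC=C(C)C)c1OCOC
F6 | step 8 | methyl (3S)-2-[2,4-bis(methoxymethoxy)-3-(3-methylbut-2-en-1-yl)benzoyl]-3-[2,4-bis(methoxymethoxy)phenyl]-5-methylhex-5-enoate (both C-2 epimers) | COC(=O)C(C(=O)c1ccc(OCOC)c(CC=C(C)C)c1OCOC)[C@@H](c1ccc(OCOC)cc1OCOC)CC(C)=C
F7 | step 8 | (2R,3E)-4-[3-acetyl-2,6-bis(methoxymethoxy)phenyl]but-3-en-2-yl (3S)-2-[2,4-bis(methoxymethoxy)-3-(3-methylbut-2-en-1-yl)benzoyl]-3-[2,4-bis(methoxymethoxy)phenyl]-5-methylhex-5-enoate (both C-2 epimers) | C[C@@H](OC(=O)C(C(=O)c1ccc(OCOC)c(CC=C(C)C)c1OCOC)[C@@H](c1ccc(OCOC)cc1OCOC)CC(C)=C)/C=C/c1c(OCOC)ccc(C(C)=O)c1OCOC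
F8 | step 8 | (3S,4E)-3-[3-acetyl-2,6-bis(methoxymethoxy)phenyl]-1-[2,4-bis(methoxymethoxy)-3-(3-methylbut-2-en-1-yl)phenyl]-2-[(1S)-1-[2,4-bis(methoxymethoxy)phenyl]-3-methylbut-3-en-1-yl]hex-4-en-1-one (both C-2 epimers) | CC(C)=CCc1c(OCOC)ccc(C(=O)C([C@@H](c2ccc(OCOC)cc2OCOC)CC(C)=C)[C@@H](c2c(OCOC)ccc(C(C)=O)c2OCOC)/C=C/C)c1OCOC
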